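**Assumptions (one line each).** Electrophilic iodination of 1 occurs at C2, which is ortho to Br, ortho to one OMe and para to the other. The Ru-catalysed dynamic kinetic reduction with the (S,S)-catalyst gives the (1S,2S) alcohol; if the opposite diastereomer forms, the catalyst enantiomer or ligand is changed. The target's stereocentres are (S) at each of the three CH carbons (CIP assignment from the SMILES).

## Retrosynthesis
1. Ampelopsin B comes from global O-demethylation of its pentamethyl ether 11.
2. The seven-membered ring is closed last among the carbocycles. It forms by a biomimetic intramolecular Friedel–Crafts hydroarylation: protonating the stilbene of 10 gives a p-anisyl benzylic cation, which resorcinol ring B captures. This sets the third stereocentre.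
3. The stilbene comes from a Heck reaction on the aryl bromide 8. The 2,3-trans-dihydrobenzofuran in 8 comes from ionisation of the benzylic alcohol 7 with capture by the ortho-OMe; this sets the trans relationship.
4. Alcohol 7 comes from dynamic kinetic asymmetric transfer hydrogenation of the α,α-diaryl ketone 6, which fixes the diarylmethine centre. Ketone 6 is built by two Pd-catalysed α-arylations of 4'-methoxyacetophenone.
5. Ring order: the dihydrobenzofuran is formed first, then the seven-membered ring.

## Route

**Step 1**
Reactants: 1, 1-bromo-3,5-dimethoxybenzene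
Product: 2, 1-bromo-2-iodo-3,5-dimethoxybenzene
Conditions: NIS, MeCN, rt
Reagents that add atoms: N-iodosuccinimide, O=C1CCC(=O)N1I
Why: Electrophilic aromatic iodination goes to the position ortho to Br and ortho/para to the two OMe groups, the most activated and least hindered site. No stereocentre is formed.

**Step 2**
Reactants: 2; 3, 4'-methoxyacetophenone
Product: 4, 2-(2-bromo-4,6-dimethoxyphenyl)-1-(4-methoxyphenyl)ethan-1-one
Conditions: Pd(dba)2 (3 mol %), Q-Phos (6 mol %), NaOtBu, THF, 70 °C
Reagents that add atoms: none
Why: Buchwald–Hartwig ketone α-arylation proceeds chemoselectively at C–I rather than the hindered C–Br. The methyl-ketone enolate is primary, so over-arylation is disfavoured by the bulky aryl group.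

**Step 3**
Reactants: 4; 5, 1-iodo-3,5-dimethoxybenzene
Product: 6, 2-(2-bromo-4,6-dimethoxyphenyl)-2-(3,5-dimethoxyphenyl)-1-(4-methoxyphenyl)ethan-1-one (racemic, epimerisable α-centre)
Conditions: Pd(OAc)2 (5 mol %), Q-Phos (10 mol %), NaOtBu, toluene, 100 °C
Reagents that add atoms: none
Why: A second α-arylation forms the triaryl methine. The aryl iodide reacts selectively over the remaining ortho-substituted aryl bromide, which is retained for the Heck step.

**Step 4**
Reactants: 6
Product: 7, (1S,2S)-2-(2-bromo-4,6-dimethoxyphenyl)-2-(3,5-dimethoxyphenyl)-1-(4-methoxyphenyl)ethan-1-ol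
Conditions: RuCl[(S,S)-TsDPEN](p-cymene) (2 mol %), HCO2H/Et3N (5:2), 40 °C
Reagents that add atoms: none (formate supplies H⁻ and H⁺ only)
Why: Noyori–Ikariya asymmetric transfer hydrogenation with dynamic kinetic resolution. The doubly benzylic α-C–H epimerises under Et3N, so one enantiomer of the ketone is reduced. This sets the diarylmethine centre that becomes C3 of the dihydrobenzofuran (the configuration that must survive to the end) and the carbinol centre.

**Step 5**
Reactants: 7
Product: 8, (2S,3S)-4-bromo-3-(3,5-dimethoxyphenyl)-6-methoxy-2-(4-methoxyphenyl)-2,3-dihydrobenzofuran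
Conditions: BBr3 (1.1 equiv), CH2Cl2, −78 → −40 °C; aq. NaHCO3 quench
Reagents that add atoms: none (methyl is lost as MeBr)
Why: Boron-assisted ionisation of the p-anisyl carbinol and 5-exo capture by the ortho-OMe, followed by O-demethylation of the oxonium (as in pterocarpan closures). The 2,3-trans ring is the thermodynamically and geometrically favoured one, so the carbinol configuration is irrelevant. The diarylmethine centre is not touched.

**Step 6**
Reactants: 8; 9, 4-methoxystyrene
Product: 10, (2S,3S)-3-(3,5-dimethoxyphenyl)-6-methoxy-2-(4-methoxyphenyl)-4-[(E)-4-methoxystyryl]-2,3-dihydrobenzofuran (ε-viniferin pentamethyl ether, (2S,3S) series)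
Conditions: Pd(OAc)2 (5 mol %), P(o-tol)3 (10 mol %), Et3N, DMF, 110 °C
Reagents that add atoms: none
Why: A Mizoroki–Heck reaction gives the E-stilbene. The benzylic ether and the stereocentres tolerate the weak base.

**Step 7**
Reactants: 10
Product: 11, pentamethyl ampelopsin B
Conditions: TfOH (20 mol %), CH2Cl2, −20 → 0 °C
Reagents that add atoms: none (H⁺ only)
Why: Brønsted-acid hydroarylation. Protonation at the carbon next to ring A gives the p-anisyl-stabilised cation, which ring B attacks through its ortho carbon, the position para to an OMe, closing the seven-membered ring. The new centre is set by the ring conformation: Ar2 is placed away from the ring-B ortho-OMe, which gives (S). Any reversible ionisation at C2 of the dihydrobenzofuran returns to trans.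

**Step 8**
Reactants: 11
Product: 12, ampelopsin B
Conditions: BBr3 (10 equiv), CH2Cl2, −78 °C → rt, 4 h; aq. NaHCO3 quench
Reagents that add atoms: none
Why: Lewis-acid cleavage of all five aryl methyl ethers. The stereocentres are not involved.

## Checks performed
- Target SMILES: 5,7-fused dibenzosuberane core, fused dihydrobenzofuran, five OH groups, (S,S,S). Compound 11 is the target SMILES with OMe in place of OH, and the tags were carried through by matching neighbour order.
- Atom balance: 8 (C25H27BrO6) → 9 (C24H23BrO5) by loss of CH3OH; Heck gives C33H32O6; Friedel–Crafts is an isomerisation; demethylation gives C28H22O6, matching ampelopsin B.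
- Functional groups: ArBr survives steps 4 and 5 and is consumed in step 6. Only methyl ethers are present as protecting groups, and they survive steps 1–7.
- Stereocentres: the diarylmethine centre (step 4) is retained to the end. The C2 centre is set trans (step 5). The third centre is set in step 7.

## Compound list
1 | 1-bromo-3,5-dimethoxybenzene | COc1cc(Br)cc(OC)c1 | starting material
2 | 1-bromo-2-iodo-3,5-dimethoxybenzene | COc1cc(Br)c(I)c(OC)c1 | intermediate
3 | 4'-methoxyacetophenone | COc1ccc(C(C)=O)cc1 | starting material
4 | 2-(2-bromo-4,6-dimethoxyphenyl)-1-(4-methoxyphenyl)ethanone | COc1ccc(C(=O)Cc2c(Br)cc(OC)cc2OC)cc1 | intermediate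
5 | 1-iodo-3,5-dimethoxybenzene | COc1cc(I)cc(OC)c1 | starting material
6 | 2-(2-bromo-4,6-dimethoxyphenyl)-2-(3,5-dimethoxyphenyl)-1-(4-methoxyphenyl)ethanone (racemic) | COc1ccc(cc1)C(=O)C(c1c(Br)cc(OC)cc1OC)c1cc(OC)cc(OC)c1 | intermediate
7 | (1S,2S)-triarylethanol | COc1ccc(cc1)[C@@H](O)[C@H](c1c(Br)cc(OC)cc1OC)c1cc(OC)cc(OC)c1 | intermediate
8 | (2S,3S)-4-bromo-2,3-dihydrobenzofuran | COc1ccc(cc1)[C@H]1Oc2cc(OC)cc(Br)c2[C@@H]1c1cc(OC)cc(OC)c1 | intermediate
9 | 4-methoxystyrene | C=Cc1ccc(OC)cc1 | starting material
10 | (2S,3S)-ε-viniferin pentamethyl ether | COc1ccc(cc1)[C@H]1Oc2cc(OC)cc(/C=C/c3ccc(OC)cc3)c2[C@@H]1c1cc(OC)cc(OC)c1 | intermediate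
11 | pentamethyl ampelopsin B | COc1ccc([C@@H]2Cc3cc(OC)cc4c3[C@H](c3cc(OC)cc(OC)c32)[C@@H](c2ccc(OC)cc2)O4)cc1 | intermediate
12 | ampelopsin B | Oc1ccc([C@@H]2Cc3cc(O)cc4c3[C@H](c3cc(O)cc(O)c32)[C@@H](c2ccc(O)cc2)O4)cc1 | target

## Totals
Total steps: 8. Longest linear sequence: 8 (1 → 2 → 4 → 6 → 7 → 8 → 10 → 11 → 12).

## Three steps most likely to fail
1. **Step 4 (dynamic kinetic transfer hydrogenation).** The α,α-diaryl ketone is very hindered, and the ee or dr may be poor. Fallback: reduce 6 with NaBH4 to the racemic alcohol, carry it through step 5 (both alcohol diastereomers give the same racemic trans ring), and resolve 8 by preparative chiral HPLC. A ketoreductase-based dynamic resolution is an alternative.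
2. **Step 3 (second α-arylation).** A hindered enolate coupling gives a tertiary centre and may stall or give reduction or homocoupling. Fallback: make the α-bromo or α-diazo derivative of 2-(3,5-dimethoxyphenyl)-1-(4-methoxyphenyl)ethanone and perform an acid-promoted Friedel–Crafts C–H alkylation of arene 1, instead of Pd coupling.
3. **Step 5 (demethylative ring closure).** BBr3 may over-demethylate, or a cation 1,2-hydride shift or E1 elimination may scramble the diarylmethine centre. Fallback: use 1,3-dibromo-2-iodo-5-methoxybenzene as the ring-A partner in steps 2 and 3, so ring A carries two equivalent ortho bromides, and close the ring by Cu-catalysed intramolecular Ullmann C–O coupling of the alcohol with retention and no carbocation.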